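**Retrosynthetic overview**
1. Target 30 ⇒ desilylation and ester reduction ⇒ C10–C11 bond by chelation-controlled addition of a (1Z,3E)-dienylmagnesium (ring A plus chain) to the ring-B α,β-epoxy aldehyde 25.
2. Dienyl unit ⇒ Negishi coupling of the ring-A E-vinylzinc with propyne-derived (Z)-2-bromopropenyl boronate 11, then B→I; the vinyl iodide ⇒ Takai olefination of lactol 6.
3. Feature on which ring A rests: carbinol carbon C5 and side-chain methine C1 are both bonded to the CMe2 carbon C6 and carry O and C7 cis, so O5 and C7 close a γ-lactone bridging C6 (5). This is the oxygen-inserted form of the cyclobutanone of chrysanthenone 2 (from (+)-verbenone 1 by photochemical 1,3-shift); the alkene of 2 is carried through the Baeyer–Villiger step as oxirane 3 to steer the migration.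
4. Ring B ⇒ diethyl 2,5-dihydroxyterephthalate 16: quinone diester, catalytic asymmetric Diels–Alder with cyclopentadiene as a removable face shield, convex-face epoxidation and hydride delivery (oxirane trans to both carbinols), retro-Diels–Alder.
5. Ring order: ring A carbocycle from the chiral pool (lactone ring formed in step 3, opened after step 5); ring B carbocycle from the arene, oxirane in step 13; the two rings are joined last.

Key step: step 3

Assumptions and remarks
- Locants in the target: ring A C1 (methine), C2(Me)=C3, C4, C5 (CHOH), C6 (CMe2); chain C7=C8–C9(Me)=C10–C11(OH); ring B C1′ (oxirane C bearing C11), C2′ (oxirane CH), C3′ (CHOH), C4′(CH2OH)=C5′, C6′ (CHOH). Bicyclic intermediates keep their own IUPAC locants.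
- The pybox antipode meant in step 12 is the one that delivers 19 as drawn; the two-point binding model does not fix it for this quinone.
- Cyclopentadiene 18 is used freshly cracked from its commercial dimer.
- (+)-Verbenone of high enantiomeric purity is assumed.

Step 1
Reactants: 1 (1R,5R)-(+)-verbenone
Product: 2 (1S,5R)-chrysanthenone
Conditions: hν (medium-pressure Hg lamp, Pyrex), cyclohexane, rt, stopped at partial conversion
Reagents that add atoms: none
Why: Photochemical 1,3-alkyl shift of the enone moves the CMe2 carbon suprafacially from C5 to C3 of verbenone, so C1 is untouched and the new bridgehead is fixed by the bicycle; short irradiation limits the ketene pathway that erodes optical purity, which is to be assayed on 2 by chiral GC.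

Step 2
Reactants: 2 (1S,5R)-chrysanthenone
Product: 3 chrysanthenone 2,3-oxide (oxirane oxygen anti to the CMe2 bridge)
Conditions: DMDO, acetone, 0 °C
Reagents that add atoms: dimethyldioxirane CC1(C)OO1
Why: Dioxirane epoxidation leaves the ketone alone and should take the trisubstituted alkene from the face away from the syn-methyl of the CMe2 bridge, as in α-pinene; the oxirane is a temporary mask whose configuration is erased in step 4.

Step 3
Reactants: 3 chrysanthenone 2,3-oxide
Product: 4 2,3-epoxy-2,8,8-trimethyl-6-oxabicyclo[3.2.1]octan-7-one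
Conditions: mCPBA, NaHCO3, CH2Cl2, 0 °C
Reagents that add atoms: meta-chloroperbenzoic acid OOC(=O)c1cccc(Cl)c1
Why: Baeyer–Villiger oxidation: the peracid adds to the strained C6 carbonyl from the face of the three-atom bridge (the other face is screened by the syn-methyl of C7), and the Criegee adduct collapses by 1,2-shift of a bridgehead carbon to oxygen with loss of m-chlorobenzoate. The closest known reaction type is the peracid oxidation of fused and bridged bicyclic cyclobutanones to γ-lactones. The new ring is not formed by cyclisation but by ring enlargement: oxygen is inserted into the C5–C6 bond, so the four-membered ketone becomes the five-membered lactone of a 6-oxabicyclo[3.2.1]octane with relief of strain. No stereocentre is created afresh; the migrating carbon keeps its configuration, so the C–O centre of ring A is the verbenone-derived bridgehead and stays cis to the carbonyl carbon left on C1. The step needs regioselectivity between two stereoelectronically equivalent bridgeheads, and the oxirane should supply it: it removes the allylic stabilisation of C1 and places a σ-withdrawing C–O bond next to it, so the CH–CH2 bridgehead C5 should migrate. The bicarbonate buffer protects the acid-labile trisubstituted oxirane.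

Step 4
Reactants: 4 2,3-epoxy-2,8,8-trimethyl-6-oxabicyclo[3.2.1]octan-7-one
Product: 5 (1S,5R)-2,8,8-trimethyl-6-oxabicyclo[3.2.1]oct-2-en-7-one
Conditions: Re2O7 (cat.), P(OPh)3, toluene, 100 °C
Reagents that add atoms: none
Why: Rhenium-catalysed oxygen-atom transfer from the oxirane to the phosphite (epoxide deoxygenation) should return the trisubstituted alkene at its original position while the lactone is inert.

Step 5
Reactants: 5 (1S,5R)-2,8,8-trimethyl-6-oxabicyclo[3.2.1]oct-2-en-7-one
Product: 6 (1S,5R)-2,8,8-trimethyl-6-oxabicyclo[3.2.1]oct-2-en-7-ol (lactol, both anomers)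
Conditions: DIBAL-H (1.1 equiv), CH2Cl2, −78 °C
Reagents that add atoms: none
Why: Partial reduction of a γ-lactone stops at the aluminium hemiacetal, and the lactol keeps the enolisable β,γ-unsaturated aldehyde masked.

Step 6
Reactants: 6 lactol
Product: 7 (1R,5S)-5-[(E)-2-iodoethenyl]-4,6,6-trimethylcyclohex-3-en-1-ol
Conditions: CrCl2, CHI3, THF/dioxane, 0 °C → rt
Reagents that add atoms: iodoform IC(I)I
Why: Takai olefination of the ring-opened hydroxy aldehyde under non-basic Cr(II) conditions should give the E-iodoalkene (anti elimination from the gem-dichromium adduct of an α-branched aldehyde) without epimerising C1 or moving the ring alkene into conjugation.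

Step 7
Reactants: 7 hydroxy vinyl iodide
Product: 8 tert-butyldimethylsilyl ether of 7
Conditions: TBSOTf, 2,6-lutidine, CH2Cl2, −78 → 0 °C
Reagents that add atoms: tert-butyldimethylsilyl triflate CC(C)(C)[Si](C)(C)OS(=O)(=O)C(F)(F)F
Why: Silylation with the triflate overcomes the hindrance of the carbinol next to CMe2 and removes the acidic proton before metalation.

Step 8
Reactants: 9 propyne
Product: 11 (Z)-2-(2-bromoprop-1-en-1-yl)-4,4,5,5-tetramethyl-1,3,2-dioxaborolane, via (Z)-(2-bromoprop-1-enyl)dibromoborane 10 (not isolated)
Conditions: BBr3, CH2Cl2, −78 °C → rt; then pinacol, rt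
Reagents that add atoms: boron tribromide BrB(Br)Br; pinacol CC(C)(O)C(C)(C)O
Why: syn-Bromoboration of the terminal alkyne puts boron on the terminal carbon with bromine cis to it, and esterification in the same flask gives the stable pinacol boronate with the Z geometry needed for C9=C10.

Step 9
Reactants: 8 silyl ether vinyl iodide; 11 (Z)-bromopropenyl boronate
Product: 14 TBS-protected ring-A (1Z,3E)-2-methylbuta-1,3-dienyl pinacol boronate, via alkenyllithium 12 (not isolated), via alkenylzinc bromide 13 (not isolated)
Conditions: t-BuLi (2 equiv), Et2O, −78 °C; ZnBr2, THF, −78 → 0 °C; then 11, Pd(t-Bu3P)2 (cat.), rt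
Reagents that add atoms: none
Why: Iodine–lithium exchange, transmetalation to zinc and Negishi coupling all proceed with retention at sp2 carbon, and palladium inserts into the C–Br bond while the boronate is inert without base, so the 7E,9Z diene is assembled.

Step 10
Reactants: 14 dienyl boronate
Product: 15 TBS-protected ring-A (1Z,3E)-1-iodo-2-methylbuta-1,3-diene
Conditions: NaOH (aq), THF, 0 °C; then I2, dark
Reagents that add atoms: iodine II
Why: Iododeboronation of the alkenyl boronate after prior formation of the hydroxy-ate complex replaces boron by iodine with retention, keeping the Z geometry; cold and dark conditions guard the diene against iodine-induced isomerisation.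

Step 11
Reactants: 16 diethyl 2,5-dihydroxyterephthalate
Product: 17 diethyl 3,6-dioxocyclohexa-1,4-diene-1,4-dicarboxylate
Conditions: Ag2O, MgSO4, toluene, rt; used at once
Reagents that add atoms: none
Why: Silver(I) oxide oxidation of a hydroquinone ester to the quinone ester under neutral anhydrous conditions avoids conjugate addition to this very electrophilic quinone.

Step 12
Reactants: 17 quinone diester; 18 cyclopentadiene
Product: 19 endo adduct diethyl 5,8-dioxo-1,4,5,8-tetrahydro-1,4-methanonaphthalene-4a,7(8aH)-dicarboxylate
Conditions: Sm(OTf)3/(S,S)-Ph-pybox (10 mol%), 4 Å MS, THF, −78 °C, slow addition of 18, dark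
Reagents that add atoms: none
Why: Lewis-acid-catalysed enantioselective Diels–Alder reaction of a 2-alkoxycarbonyl quinone: two-point binding of the β-keto ester unit to the pybox–lanthanide selects one enantioface of the (symmetry-equivalent) ester-bearing alkenes, and the endo adduct sets the two ring-fusion centres that relay chirality to ring B; the angular ester blocks aromatisation.

Step 13
Reactants: 19 endo adduct
Product: 20 6,7-epoxide of 19 (oxirane on the convex face)
Conditions: 30% H2O2, NaHCO3, THF–H2O, 0 °C
Reagents that add atoms: hydrogen peroxide OO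
Why: Weitz–Scheffer nucleophilic epoxidation of the doubly activated alkene should occur from the convex face, cis to the angular ester and away from the norbornene bridge, which fixes the oxirane carbons C1′ and C2′.

Step 14
Reactants: 20 epoxy diketone
Product: 21 endo,endo-5,8-diol of 20
Conditions: NaBH4, CeCl3·7H2O, MeOH/CH2Cl2, −78 °C
Reagents that add atoms: none
Why: Luche reduction delivers hydride to both ketones from the open convex face (the concave face is closed by the norbornene alkene), so both hydroxyls point to the concave side, trans to the oxirane and cis to each other, while the esters are untouched at −78 °C.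

Step 15
Reactants: 21 diol
Product: 22 5,8-bis(tert-butyldimethylsilyl) ether of 21
Conditions: TBSOTf, 2,6-lutidine, CH2Cl2, 0 °C → rt
Reagents that add atoms: tert-butyldimethylsilyl triflate CC(C)(C)[Si](C)(C)OS(=O)(=O)C(F)(F)F
Why: Triflate-mediated silylation protects the two hindered endo carbinols as ethers that survive hydride, heat and organometallic reagents.

Step 16
Reactants: 22 bis-silyl ether diester
Product: 23 7-(hydroxymethyl) compound (oxirane-bound ester reduced, angular ester kept)
Conditions: DIBAL-H (2.2 equiv), CH2Cl2, −78 °C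
Reagents that add atoms: none
Why: Chemoselective DIBAL reduction: the glycidic ester is activated by the α-oxygen and tied back by the three-membered ring, whereas the angular ester sits on a fully carbon-substituted neopentyl centre and should not react at −78 °C.

Step 17
Reactants: 23 tricyclic epoxy alcohol
Product: 24 ethyl 3,6-bis(tert-butyldimethylsilyloxy)-4,5-epoxy-4-(hydroxymethyl)cyclohex-1-ene-1-carboxylate
Conditions: Ph2O, 230 °C, N2 stream
Reagents that add atoms: none
Why: Retro-Diels–Alder extrusion of cyclopentadiene, eased by the quaternary ring-fusion carbon and the conjugated ester formed, unveils the C4′=C5′ alkene; the oxirane and carbinol centres are not involved.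

Step 18
Reactants: 24 epoxy alcohol
Product: 25 ethyl 3,6-bis(tert-butyldimethylsilyloxy)-4,5-epoxy-4-formylcyclohex-1-ene-1-carboxylate
Conditions: Dess–Martin periodinane, NaHCO3, CH2Cl2, rt
Reagents that add atoms: none
Why: Dess–Martin oxidation of the primary alcohol under buffered conditions gives the aldehyde, which has no α-hydrogen and cannot epimerise.

Step 19
Reactants: 15 dienyl iodide; 25 epoxy aldehyde
Product: 28 (11S)-carbinol with ring A O-TBS and ring B bis-O-TBS and ethyl ester, via dienyllithium 26 (not isolated), via dienylmagnesium bromide 27 (not isolated)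
Conditions: t-BuLi (2 equiv), Et2O, −78 °C; MgBr2·OEt2, −78 °C; then 25, CH2Cl2, −78 °C
Reagents that add atoms: none
Why: Iodine–lithium exchange with retention, transmetalation to magnesium and chelation-controlled 1,2-addition: Mg bridges the aldehyde and oxirane oxygens and the dienyl group should enter from the C2′–H flank, away from the C6′ silyloxy group, setting C11 as S, while the aldehyde outruns the ester at −78 °C.

Step 20
Reactants: 28 coupled ester
Product: 29 allylic alcohol (C4′–CH2OH) with three O-TBS groups
Conditions: DIBAL-H (4 equiv), CH2Cl2, −78 °C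
Reagents that add atoms: none
Why: DIBAL 1,2-reduction of the α,β-unsaturated ester gives the allylic alcohol at a temperature at which the oxirane next to the aluminium alkoxide should not be opened.

Step 21
Reactants: 29 tris-silyl ether
Product: 30 target CNP0389279.1
Conditions: TBAF, AcOH, THF, 0 → 40 °C
Reagents that add atoms: none
Why: Fluoride-mediated desilylation removes all three TBS groups, and buffering with acetic acid keeps alkoxide concentration low so that Payne migration of the trans-hydroxy oxirane is suppressed.

**Compound list**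
1 | (1R,5R)-(+)-verbenone | CC1=CC(=O)[C@@H]2C[C@H]1C2(C)C | starting material
2 | (1S,5R)-chrysanthenone (2,7,7-trimethylbicyclo[3.1.1]hept-2-en-6-one) | CC1=CC[C@H]2C(=O)[C@@H]1C2(C)C | intermediate
3 | chrysanthenone 2,3-oxide (2,3-epoxy-2,7,7-trimethylbicyclo[3.1.1]heptan-6-one, oxirane O anti to the CMe2 bridge) | C[C@]12O[C@H]1C[C@H]3C(=O)[C@@H]2C3(C)C | intermediate
4 | 2,3-epoxy-2,8,8-trimethyl-6-oxabicyclo[3.2.1]octan-7-one | C[C@]12O[C@H]1C[C@H]3OC(=O)[C@@H]2C3(C)C | intermediate
5 | (1S,5R)-2,8,8-trimethyl-6-oxabicyclo[3.2.1]oct-2-en-7-one | CC1=CC[C@H]2OC(=O)[C@@H]1C2(C)C | intermediate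
6 | (1S,5R)-2,8,8-trimethyl-6-oxabicyclo[3.2.1]oct-2-en-7-ol (anomeric mixture) | CC1=CC[C@H]2OC(O)[C@@H]1C2(C)C | intermediate
7 | (1R,5S)-5-[(E)-2-iodoethenyl]-4,6,6-trimethylcyclohex-3-en-1-ol (OH and iodovinyl cis) | CC1=CC[C@@H](O)C(C)(C)[C@H]1/C=C/I | intermediate
8 | tert-butyldimethylsilyl ether of 7 | CC1=CC[C@@H](O[Si](C)(C)C(C)(C)C)C(C)(C)[C@H]1/C=C/I | intermediate
9 | propyne | CC#C | starting material
10 | (Z)-(2-bromoprop-1-enyl)dibromoborane | C/C(Br)=C/B(Br)Br | intermediate
11 | (Z)-2-(2-bromoprop-1-en-1-yl)-4,4,5,5-tetramethyl-1,3,2-dioxaborolane | C/C(Br)=C/B1OC(C)(C)C(C)(C)O1 | intermediate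
12 | (E)-alkenyllithium from 8 | CC1=CC[C@@H](O[Si](C)(C)C(C)(C)C)C(C)(C)[C@H]1/C=C/[Li] | intermediate
13 | (E)-alkenylzinc bromide from 8 | CC1=CC[C@@H](O[Si](C)(C)C(C)(C)C)C(C)(C)[C@H]1/C=C/[Zn]Br | intermediate
14 | TBS-protected ring-A (1Z,3E)-2-methylbuta-1,3-dienyl pinacol boronate | CC1=CC[C@@H](O[Si](C)(C)C(C)(C)C)C(C)(C)[C@H]1/C=C/C(C)=C\B1OC(C)(C)C(C)(C)O1 | intermediate
15 | TBS-protected ring-A (1Z,3E)-1-iodo-2-methylbuta-1,3-diene | CC1=CC[C@@H](O[Si](C)(C)C(C)(C)C)C(C)(C)[C@H]1/C=C/C(C)=C\I | intermediate
16 | diethyl 2,5-dihydroxyterephthalate | CCOC(=O)c1cc(O)c(cc1O)C(=O)OCC | starting material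
17 | diethyl 3,6-dioxocyclohexa-1,4-diene-1,4-dicarboxylate | CCOC(=O)C1=CC(=O)C(C(=O)OCC)=CC1=O | intermediate
18 | cyclopentadiene | C1C=CC=C1 | starting material
19 | endo adduct, diethyl 5,8-dioxo-1,4,5,8-tetrahydro-1,4-methanonaphthalene-4a,7(8aH)-dicarboxylate | CCOC(=O)C1=CC(=O)[C@]2(C(=O)OCC)[C@@H]3C=C[C@@H](C3)[C@@H]2C1=O | intermediate
20 | 6,7-epoxide of 19, oxirane O on the convex face (cis to the angular ester) | CCOC(=O)[C@]12O[C@H]1C(=O)[C@]3(C(=O)OCC)[C@@H]4C=C[C@@H](C4)[C@@H]3C2=O | intermediate
21 | endo,endo-5,8-diol of 20, both OH trans to the oxirane O | CCOC(=O)[C@]12O[C@H]1[C@H](O)[C@]3(C(=O)OCC)[C@@H]4C=C[C@@H](C4)[C@@H]3[C@@H]2O | intermediate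
22 | 5,8-bis(tert-butyldimethylsilyl) ether of 21 | CCOC(=O)[C@]12O[C@H]1[C@H](O[Si](C)(C)C(C)(C)C)[C@]3(C(=O)OCC)[C@@H]4C=C[C@@H](C4)[C@@H]3[C@@H]2O[Si](C)(C)C(C)(C)C | intermediate
23 | 7-(hydroxymethyl) analogue of 22 (angular ethyl ester kept) | OC[C@]12O[C@H]1[C@H](O[Si](C)(C)C(C)(C)C)[C@]3(C(=O)OCC)[C@@H]4C=C[C@@H](C4)[C@@H]3[C@@H]2O[Si](C)(C)C(C)(C)C | intermediate
24 | ethyl 3,6-bis(tert-butyldimethylsilyloxy)-4,5-epoxy-4-(hydroxymethyl)cyclohex-1-ene-1-carboxylate, both silyloxy groups trans to the oxirane O | OC[C@]12O[C@H]1[C@H](O[Si](C)(C)C(C)(C)C)C(C(=O)OCC)=C[C@@H]2O[Si](C)(C)C(C)(C)C | intermediate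
25 | ethyl 3,6-bis(tert-butyldimethylsilyloxy)-4,5-epoxy-4-formylcyclohex-1-ene-1-carboxylate | O=C[C@]12O[C@H]1[C@H](O[Si](C)(C)C(C)(C)C)C(C(=O)OCC)=C[C@@H]2O[Si](C)(C)C(C)(C)C | intermediate
26 | (1Z,3E)-dienyllithium from 15 | CC1=CC[C@@H](O[Si](C)(C)C(C)(C)C)C(C)(C)[C@H]1/C=C/C(C)=C\[Li] | intermediate
27 | (1Z,3E)-dienylmagnesium bromide from 15 | CC1=CC[C@@H](O[Si](C)(C)C(C)(C)C)C(C)(C)[C@H]1/C=C/C(C)=C\[Mg]Br | intermediate
28 | (11S)-carbinol, ring A O-TBS, ring B 3′,6′-bis-O-TBS, C4′ ethyl ester | CC1=CC[C@@H](O[Si](C)(C)C(C)(C)C)C(C)(C)[C@H]1/C=C/C(C)=C\[C@H](O)[C@]12O[C@H]1[C@H](O[Si](C)(C)C(C)(C)C)C(C(=O)OCC)=C[C@@H]2O[Si](C)(C)C(C)(C)C | intermediate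
29 | tris-O-TBS ether of the target (free C11–OH and C4′–CH2OH) | CC1=CC[C@@H](O[Si](C)(C)C(C)(C)C)C(C)(C)[C@H]1/C=C/C(C)=C\[C@H](O)[C@]12O[C@H]1[C@H](O[Si](C)(C)C(C)(C)C)C(CO)=C[C@@H]2O[Si](C)(C)C(C)(C)C | intermediate
30 | CNP0389279.1 | CC1=CC[C@@H](O)C(C)(C)[C@H]1/C=C/C(C)=C\[C@H](O)[C@]12O[C@H]1[C@H](O)C(CO)=C[C@@H]2O | target

**Totals**
Total step count: 21. Longest linear sequence: 12 steps (1–7, 9, 10, 19–21); the ring-B branch (11–18) and the boronate (8) are convergent.

**Steps most likely to fail**

Step 3. The oxirane-bearing bridgehead may migrate instead of C5, or the pinene-oxide-type oxirane may rearrange under the acidic by-product before oxygen insertion. The fallback sets out from 2 and drops the masking: a Baeyer–Villiger monooxygenase (cyclohexanone-monooxygenase type, whole cells or isolated enzyme with NADPH recycling, variants screened for migration of C5) oxidises the alkene-bearing ketone itself. Regiocontrol then comes from the active site and not from the substrate. This should give 5 directly, where the route is rejoined; steps 2 and 4 are omitted.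

Step 19. Facial selection at the aldehyde may be poor if the magnesium chelate with the oxirane oxygen does not dominate over the open Cornforth-type arrangement, and the Lewis acid may open the oxirane. The fallback sets out from 15 and 25 and replaces substrate control by reagent control: a Nozaki–Hiyama–Kishi coupling (CrCl2, NiCl2 cat., chiral sulfonamide ligand of the Kishi type, Et3N, THF or MeCN), with the ligand antipode chosen for the 11S carbinol. It rejoins the route at 28.

Step 12. The uncatalysed cycloaddition of the very electron-poor quinone may compete with the catalysed one and lower the enantiomeric purity of all ring-B material. The fallback sets out from 17 and resolves instead of inducing. The thermal reaction with 18 (CH2Cl2, −78 °C) gives 19 together with its enantiomer ent-19 F1. Steps 13 and 14 carry both antipodes on, through ent-20 F2, to 21 and ent-21 F3. A lipase-catalysed acylation (lipase PS, vinyl acetate, t-BuOMe), with the enzyme selected from a screen so that the unwanted antipode reacts, converts F3 into the 8-O-acetate of ent-21 F4. Unreacted 21 is separated by chromatography and the route is rejoined at 21.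

Further compounds
F0 | step 3 | none | none
F0 | step 19 | none | none
F1 | step 12 | ent-19 | CCOC(=O)C1=CC(=O)[C@@]2(C(=O)OCC)[C@H]3C=C[C@H](C3)[C@H]2C1=O
F2 | step 12 | ent-20 | CCOC(=O)[C@@]12O[C@@H]1C(=O)[C@@]3(C(=O)OCC)[C@H]4C=C[C@H](C4)[C@H]3C2=O
F3 | step 12 | ent-21 | CCOC(=O)[C@@]12O[C@@H]1[C@@H](O)[C@@]3(C(=O)OCC)[C@H]4C=C[C@H](C4)[C@H]3[C@H]2O
F4 | step 12 | 8-O-acetate of ent-21 | CCOC(=O)[C@@]12O[C@@H]1[C@@H](O)[C@@]3(C(=O)OCC)[C@H]4C=C[C@H](C4)[C@H]3[C@H]2OC(C)=O
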